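**Retrosynthetic overview**

- The strategy rests on the substitution of each benzene ring: counted from the biaryl carbon C1, oxygen sits on C2, C4 and C6, acetyl on C3 and methyl on C5. Each ring is therefore an acylphloroglucinol, a folded tetraketide whose C1 is the α-carbon of a β-keto ester.
- Contortin 13 is traced back through C–O operations only (desilylation, two O-methylations) to hexol 9. Both arenes of 9 are then opened at C2–C3 and C2'–C3' to the 3,3'-bipyranone 7, in which the C1–C1' bond already exists as an sp3-derived C3–C3' link.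
- 7 comes from the tetraketo diester 5 by lactonisation and ketal removal; 5 from dimer 3 and two molecules of ketal ester 4 by twofold γ-acylation; 3 from two molecules of methyl 3-oxopentanoate 1 by iodine coupling of the enolate.
- Ring order: two pyranone rings (step 3, temporary), both benzene rings at once (step 4), then a temporary seven-membered silylene ring across O–C2/O–C2' (step 6) that keeps the C2 hydroxyls free while C4–OH is methylated.

Key step: step 4

Remark: the target SMILES defines no axial configuration, so the tetra-ortho-substituted biaryl is made as the racemate; the sp3 stereocentres of 3, 5 and 8 are uncontrolled and are erased later.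

**Route**

Step 1
Reactants: 1 methyl 3-oxopentanoate (2 equiv)
Product: 3 dimethyl 2,3-dipropanoylbutanedioate, via methyl 2-iodo-3-oxopentanoate 2 (not isolated)
Conditions: NaH, THF, 0 °C; then I2 (0.5 equiv), 0 °C → rt; aq. Na2S2O3/NH4Cl work-up
Reagents that add atoms: none
Why: Classical oxidative dimerisation of a β-keto ester sodium enolate, in which iodine α-iodinates half of the enolate and the other half displaces iodide (SN2) to form the future C1–C1' bond; the two stereocentres form without control and do not matter, and the neutral work-up avoids acid-induced furan closure of the 1,4-diketone.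

Step 2
Reactants: 3 dimethyl 2,3-dipropanoylbutanedioate; 4 ethyl 2-(2-methyl-1,3-dioxolan-2-yl)acetate (2.3 equiv)
Product: 5 dimethyl 2,3-bis[2-methyl-4-(2-methyl-1,3-dioxolan-2-yl)-3-oxobutanoyl]butanedioate
Conditions: NaH (4.5 equiv), THF, 0 °C; n-BuLi (2.2 equiv), 0 °C; 4, 0 °C → rt; AcOH, −20 °C
Reagents that add atoms: none
Why: Twofold γ-acylation of a β-keto ester dianion (Claisen condensation): NaH gives the bis(sodium enolate), n-BuLi removes one propionyl CH2 proton on each half, the two carbanions add to ester 4 and expel ethoxide, and the surplus NaH takes up the acidic diketone proton of the product so that unreacted carbanion is not quenched, while the dioxolane keeps the terminal ketone out of the base chemistry.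

Step 3
Reactants: 5 dimethyl 2,3-bis[2-methyl-4-(2-methyl-1,3-dioxolan-2-yl)-3-oxobutanoyl]butanedioate
Product: 7 4,4'-dihydroxy-5,5'-dimethyl-6,6'-bis(2-oxopropyl)-3,3'-bi(2H-pyran)-2,2'-dione, via bis-dioxolane bipyranone 6 (not isolated)
Conditions: DBU (3 equiv), PhMe, 90 °C; then 2 M HCl, THF, rt
Reagents that add atoms: water (O)
Why: Base-mediated lactonisation of a 3,5-dioxo ester (the enolate oxygen of the ketone next to the side chain acylates the ester, loss of methanol) drains to the stable pyranonate salt while the ketone is still masked, so that neither a free 1,3,5-triketone nor the 1,4-diketone of 5 meets strong acid, and the mild aqueous acid that follows only hydrolyses the two dioxolanes.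

Step 4
Reactants: 7 4,4'-dihydroxy-5,5'-dimethyl-6,6'-bis(2-oxopropyl)-3,3'-bi(2H-pyran)-2,2'-dione
Product: 9 3,3'-diacetyl-5,5'-dimethylbiphenyl-2,2',4,4',6,6'-hexol, via magnesium chelate of bis(trioxo ester) 8 (not isolated)
Conditions: Mg(OMe)2 (10 equiv), MeOH, reflux, Ar; cold 1 M HCl work-up
Reagents that add atoms: none
Why: Magnesium-bound methoxide adds to each lactone carbonyl (future arene C2) and opens both pyranones to the chelated bis(methyl 3,5,7-trioxo ester) 8, in which the methylene between the two ketones of each half (future C3) is the most acidic carbon; its enolate attacks the ester carbonyl, methoxide leaves and the cyclohexanetrione enolises to the arene, which forms C2–C3 and C2'–C3'. The closest known reaction type is the Mg(OMe)2-induced Claisen cyclisation of 6-(2-oxoalkyl)-4-hydroxy-2-pyranones and of 3,5,7-trioxo esters to acylphloroglucinols, here run twice on one molecule. Each benzene ring closes by a 6-exo-trig acyl substitution (Dieckmann-type Claisen condensation). No stereocentre is formed, and the sp3 centres of 8, including the two at the future biaryl carbons, vanish on enolisation. The selectivity needed is Claisen rather than aldol folding: attack of C1 on the terminal ketone, or a five-membered closure onto the twin's ester, would give adducts with a quaternary carbon that cannot aromatise and revert, the terminal methyl is far less acidic than the doubly activated methylene, and magnesium holds the β-dicarbonyl units as chelated enolates that are poor aldol acceptors. Only the fold that ends in a phenoxide is irreversible, and the C1–C1' bond is never touched, so the hindered biaryl should emerge without any aryl–aryl coupling.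

Step 5
Reactants: 9 3,3'-diacetyl-5,5'-dimethylbiphenyl-2,2',4,4',6,6'-hexol
Product: 10 3,3'-diacetyl-6,6'-dimethoxy-5,5'-dimethylbiphenyl-2,2',4,4'-tetrol
Conditions: Me2SO4 (2.1 equiv), K2CO3, acetone, 0 °C → rt, Ar
Reagents that add atoms: dimethyl sulfate COS(=O)(=O)OC
Why: Williamson O-methylation that should stop at the C6 and C6' hydroxyls, which are para to the acetyl groups and hence the most acidic and the only ones not hydrogen-bonded to a carbonyl, as in the para-selective monomethylation of phloroacetophenone.

Step 6
Reactants: 10 3,3'-diacetyl-6,6'-dimethoxy-5,5'-dimethylbiphenyl-2,2',4,4'-tetrol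
Product: 11 4,8-diacetyl-6,6-di-tert-butyl-3,9-dihydroxy-1,11-dimethoxy-2,10-dimethyldibenzo[d,f][1,3,2]dioxasilepine
Conditions: tBu2Si(OTf)2 (1.05 equiv), 2,6-lutidine, CH2Cl2 (0.01 M), 0 °C → rt
Reagents that add atoms: di-tert-butylsilyl bis(trifluoromethanesulfonate) CC(C)(C)[Si](OS(=O)(=O)C(F)(F)F)(OS(=O)(=O)C(F)(F)F)C(C)(C)C
Why: Silylene acetal formation: only the two oxygens on C2 and C2', ortho and ortho' to the biaryl bond, can be spanned by one silicon (seven-membered ring), the C4 hydroxyls lie para to the axis and cannot be bridged, and the hydrogen-bonded 2,2'-biphenol pair is expected to be the more acidic site, so that the second Si–O bond closes intramolecularly once the first is made.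

Step 7
Reactants: 11 4,8-diacetyl-6,6-di-tert-butyl-3,9-dihydroxy-1,11-dimethoxy-2,10-dimethyldibenzo[d,f][1,3,2]dioxasilepine
Product: 12 4,8-diacetyl-6,6-di-tert-butyl-1,3,9,11-tetramethoxy-2,10-dimethyldibenzo[d,f][1,3,2]dioxasilepine
Conditions: MeI (excess), Ag2O, 4 Å MS, DMF, rt, dark
Reagents that add atoms: iodomethane CI
Why: Purdie-type methylation with Ag2O and MeI is neutral and offers no nucleophile for silicon, so the only free hydroxyls left (C4 and C4', hydrogen-bonded to acetyl) should be etherified while the hindered di-tert-butylsilylene stays in place.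

Step 8
Reactants: 12 4,8-diacetyl-6,6-di-tert-butyl-1,3,9,11-tetramethoxy-2,10-dimethyldibenzo[d,f][1,3,2]dioxasilepine
Product: 13 contortin, 3,3'-diacetyl-4,4',6,6'-tetramethoxy-5,5'-dimethylbiphenyl-2,2'-diol (racemic)
Conditions: HF·pyridine, THF, 0 °C → rt
Reagents that add atoms: none
Why: Fluoride cleavage of both Si–O bonds, driven by the strength of the Si–F bond, should free the two C2 hydroxyls without touching aryl methyl ethers or aryl ketones.

**Compound list**

1 | methyl 3-oxopentanoate | CCC(=O)CC(=O)OC | starting material
2 | methyl 2-iodo-3-oxopentanoate | CCC(=O)C(I)C(=O)OC | intermediate (step 1, not isolated)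
3 | dimethyl 2,3-dipropanoylbutanedioate (mixture of meso and racemic forms) | CCC(=O)C(C(=O)OC)C(C(=O)OC)C(=O)CC | intermediate
4 | ethyl 2-(2-methyl-1,3-dioxolan-2-yl)acetate | CCOC(=O)CC1(C)OCCO1 | starting material
5 | dimethyl 2,3-bis[2-methyl-4-(2-methyl-1,3-dioxolan-2-yl)-3-oxobutanoyl]butanedioate (diastereomer mixture) | COC(=O)C(C(=O)C(C)C(=O)CC1(C)OCCO1)C(C(=O)OC)C(=O)C(C)C(=O)CC1(C)OCCO1 | intermediate
6 | 4,4'-dihydroxy-5,5'-dimethyl-6,6'-bis[(2-methyl-1,3-dioxolan-2-yl)methyl]-3,3'-bi(2H-pyran)-2,2'-dione | CC1(CC2=C(C)C(O)=C(C(=O)O2)C2=C(O)C(C)=C(CC3(C)OCCO3)OC2=O)OCCO1 | intermediate (step 3, not isolated)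
7 | 4,4'-dihydroxy-5,5'-dimethyl-6,6'-bis(2-oxopropyl)-3,3'-bi(2H-pyran)-2,2'-dione | CC(=O)CC1=C(C)C(O)=C(C(=O)O1)C1=C(O)C(C)=C(CC(C)=O)OC1=O | intermediate
8 | dimethyl 2,3-bis(2-methyl-3,5-dioxohexanoyl)butanedioate, present as its magnesium chelate | COC(=O)C(C(=O)C(C)C(=O)CC(C)=O)C(C(=O)OC)C(=O)C(C)C(=O)CC(C)=O | intermediate (step 4, not isolated)
9 | 3,3'-diacetyl-5,5'-dimethylbiphenyl-2,2',4,4',6,6'-hexol | CC(=O)c1c(O)c(C)c(O)c(-c2c(O)c(C)c(O)c(C(C)=O)c2O)c1O | intermediate
10 | 3,3'-diacetyl-6,6'-dimethoxy-5,5'-dimethylbiphenyl-2,2',4,4'-tetrol (racemic) | CC(=O)c1c(O)c(C)c(OC)c(-c2c(OC)c(C)c(O)c(C(C)=O)c2O)c1O | intermediate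
11 | 4,8-diacetyl-6,6-di-tert-butyl-3,9-dihydroxy-1,11-dimethoxy-2,10-dimethyldibenzo[d,f][1,3,2]dioxasilepine (racemic) | CC(=O)c1c(O)c(C)c(OC)c2c1O[Si](C(C)(C)C)(C(C)(C)C)Oc1c-2c(OC)c(C)c(O)c1C(C)=O | intermediate
12 | 4,8-diacetyl-6,6-di-tert-butyl-1,3,9,11-tetramethoxy-2,10-dimethyldibenzo[d,f][1,3,2]dioxasilepine (racemic) | CC(=O)c1c(OC)c(C)c(OC)c2c1O[Si](C(C)(C)C)(C(C)(C)C)Oc1c-2c(OC)c(C)c(OC)c1C(C)=O | intermediate
13 | contortin, 3,3'-diacetyl-4,4',6,6'-tetramethoxy-5,5'-dimethylbiphenyl-2,2'-diol (racemic) | COc1c(C)c(OC)c(-c2c(O)c(C(C)=O)c(OC)c(C)c2OC)c(O)c1C(C)=O | target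

**Step count and risks**

Total step count: 8. Longest linear sequence: 8 steps (1 → 13); 4 is used as purchased.

Steps most likely to fail:

1. Step 4 (key step). The methanolysis may stall because each pyranone sits as an unreactive magnesium pyranonate, only one half may fold, methoxide may strip acetyl units from 8 by retro-Claisen cleavage, and the electron-rich hexol may oxidise in air or close to a dibenzofuran during acidic work-up. The fallback gives up the fold and makes the biaryl bond by aryl–aryl coupling. Because every numbered compound before 9 depends on the failed fold, it sets out from none of them but from commercial 2,4,6-trimethoxytoluene F1, and it comes back to the route at 9. Friedel–Crafts acetylation (AcCl, SnCl4, CH2Cl2, −10 °C) would give 1-(2,4,6-trimethoxy-3-methylphenyl)ethan-1-one F2. Iodination of the one free ring position (N-iodosuccinimide, cat. CF3CO2H, MeCN) would give 1-(3-iodo-2,4,6-trimethoxy-5-methylphenyl)ethan-1-one F3. Ullmann homocoupling (activated copper powder, DMF, 150 °C) would give 3,3'-diacetyl-2,2',4,4',6,6'-hexamethoxy-5,5'-dimethylbiphenyl F4, and exhaustive demethylation (BBr3, CH2Cl2, −78 °C → rt) would deliver 9.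

2. Step 2. The tetraanion may form incompletely or precipitate, acylation may occur on one half only, and the carbanion may deprotonate ester 4, which then loses its dioxolane oxygen by β-elimination. The fallback reverses the order of chain extension and coupling; it sets out from 1 (with 4) and comes back at 5. The simple dianion of 1 (NaH, then n-BuLi, THF, 0 °C) would be acylated with 4 to give methyl 4-methyl-6-(2-methyl-1,3-dioxolan-2-yl)-3,5-dioxohexanoate F5. Its dianion (LiN(iPr)2, 2 equiv, THF, −78 °C; charges on the carbon between the ketones and on the carbon next to the ester) would then be oxidised with I2 (0.5 equiv). By analogy with the iodine coupling of β-diketone dianions at their more reactive terminus, the bond should form between the two ester α-carbons and give 5.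

3. Step 6. The first Si–O bond may form at a C4 hydroxyl; the resulting silyl triflate cannot close a ring and would link two molecules or end as a silanol, and the bridge may form incompletely on the twisted biaryl. The fallback replaces the silicon tether by an acyl tether whose misplaced acyl groups fall off on aqueous work-up; it sets out from 10 and comes back at 13. Carbonyldiimidazole (THF, rt → 50 °C), followed by aqueous work-up, would leave only the bridged carbonate, 4,8-diacetyl-3,9-dihydroxy-1,11-dimethoxy-2,10-dimethyldibenzo[d,f][1,3]dioxepin-6-one F6, with unreacted 10 recovered. Methylation (MeI, Ag2O, 4 Å MS, CH2Cl2) would give 4,8-diacetyl-1,3,9,11-tetramethoxy-2,10-dimethyldibenzo[d,f][1,3]dioxepin-6-one F7, and mild methanolysis (K2CO3, MeOH, 0 °C) would release 13.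

Further compounds
F1 | step 4 | 2,4,6-trimethoxytoluene | COc1cc(OC)c(C)c(OC)c1
F2 | step 4 | 1-(2,4,6-trimethoxy-3-methylphenyl)ethan-1-one | CC(=O)c1c(OC)cc(OC)c(C)c1OC
F3 | step 4 | 1-(3-iodo-2,4,6-trimethoxy-5-methylphenyl)ethan-1-one | CC(=O)c1c(OC)c(I)c(OC)c(C)c1OC
F4 | step 4 | 3,3'-diacetyl-2,2',4,4',6,6'-hexamethoxy-5,5'-dimethylbiphenyl | CC(=O)c1c(OC)c(C)c(OC)c(-c2c(OC)c(C)c(OC)c(C(C)=O)c2OC)c1OC
F5 | step 2 | methyl 4-methyl-6-(2-methyl-1,3-dioxolan-2-yl)-3,5-dioxohexanoate | COC(=O)CC(=O)C(C)C(=O)CC1(C)OCCO1
F6 | step 6 | 4,8-diacetyl-3,9-dihydroxy-1,11-dimethoxy-2,10-dimethyldibenzo[d,f][1,3]dioxepin-6-one | CC(=O)c1c(O)c(C)c(OC)c2c1OC(=O)Oc1c-2c(OC)c(C)c(O)c1C(C)=O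
F7 | step 6 | 4,8-diacetyl-1,3,9,11-tetramethoxy-2,10-dimethyldibenzo[d,f][1,3]dioxepin-6-one | CC(=O)c1c(OC)c(C)c(OC)c2c1OC(=O)Oc1c-2c(OC)c(C)c(OC)c1C(C)=O
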